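**Plan**

- Cuts, working backwards: the two ring A acetals; the C4 carbonyl and the O1–C2 bond of ring D; the ring C bonds C1'–C2' and C5'–C6'; the ynone arm and furan ring B; the C7–CMe2 bond on ring A.
- Enabling feature: ring C is a resorcinol with oxygen on C3' and C5', hydrogen on C4' and carbon on the other three atoms (prenyl on C2', benzofuran C2 on C1', ring D carbon C4 on C6'). This is the pattern left by a 1,3-dioxygenated diene (C5'–C4'–C3'–C2') adding to an acyl alkyne (C1'≡C6').
- Forward: ring A is dressed by a chelation-directed Claisen shift, ring B is closed by Rap–Stoermer condensation and its acetyl group is turned into the ynone. Ring C then arises by Diels–Alder aromatisation with a prenylated acetoacetate bis(silyl enol ether), and ring D by oxa-Michael closure.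
- Endgame: the ring D carbonyl is taken to CH2 with borohydride through a para-quinone methide, and the acetals are cleaved.
- Stereochemistry: the target has no stereocentre. Only the 3Z geometry of the diene matters (set on enolisation), and every sp3 centre made on the way is racemic and later erased.

Key step: step 12

Remark: rotation about the C2–C1' benzofuran–aryl bond is taken as free, so no atropisomerism is considered.

Labels: ring A = benzo ring of the benzofuran, ring B = furan, ring C = resorcinol ring (C1'–C6'), ring D = dihydropyran. Ar = 4,6-bis(methoxymethoxy)-7-(2-methylbut-3-en-2-yl)-1-benzofuran-2-yl. Chroman numbering for ring C/D compounds: C5 = C1', C6 = C2', C7 = C3', C8 = C4', C8a = C5', C4a = C6'.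

**Route**

Step 1
Reactants: 1 2,4,6-trihydroxybenzaldehyde; 2 prenyl bromide (1-bromo-3-methylbut-2-ene)
Product: 3 2,6-dihydroxy-4-(3-methylbut-2-enyloxy)benzaldehyde
Conditions: K2CO3 (1.0 equiv), acetone, 25 °C
Reagents that add atoms: none
Why: Williamson etherification, in which the 4-hydroxyl is the only one not held in a hydrogen bond to the formyl group and is the most acidic, so one equivalent of base and bromide in a polar aprotic medium should alkylate it on oxygen.

Step 2
Reactants: 3 2,6-dihydroxy-4-(3-methylbut-2-enyloxy)benzaldehyde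
Product: 4 2-hydroxy-6-(methoxymethoxy)-4-(3-methylbut-2-enyloxy)benzaldehyde
Conditions: MOMCl (1.1 equiv), i-Pr2NEt, CH2Cl2, 0 °C
Reagents that add atoms: chloromethyl methyl ether, COCCl
Why: Acetal protection (methoxymethylation) of one of two equivalent hydroxyls, after which the remaining one stays locked in the hydrogen bond to the aldehyde and should resist a second alkylation.

Step 3
Reactants: 4 2-hydroxy-6-(methoxymethoxy)-4-(3-methylbut-2-enyloxy)benzaldehyde
Product: 6 2,4-dihydroxy-6-(methoxymethoxy)-3-(2-methylbut-3-en-2-yl)benzaldehyde, via ortho-dienone 5 (not isolated)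
Conditions: PhNEt2, 190 °C, sealed tube, argon, short reaction time
Reagents that add atoms: none
Why: Aromatic Claisen rearrangement ([3,3] shift to dienone 5, then enolisation), in which the position para to the ether oxygen carries the formyl group so that no onward Cope migration is possible, and the hydrogen bond between the C2 hydroxyl and the aldehyde fixes double-bond character in C3–C4, which should send the allyl unit, inverted to 1,1-dimethylallyl, to C3 and not to C5.

Step 4
Reactants: 6 2,4-dihydroxy-6-(methoxymethoxy)-3-(2-methylbut-3-en-2-yl)benzaldehyde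
Product: 7 2-hydroxy-4,6-bis(methoxymethoxy)-3-(2-methylbut-3-en-2-yl)benzaldehyde
Conditions: MOMCl (1.2 equiv), i-Pr2NEt, CH2Cl2, 0 to 25 °C
Reagents that add atoms: chloromethyl methyl ether, COCCl
Why: Selective methoxymethylation, since the new 4-hydroxyl is free whereas the 2-hydroxyl is chelated to the aldehyde and shielded on both sides, so a slight excess of reagent should cap O4 only.

Step 5
Reactants: 7 2-hydroxy-4,6-bis(methoxymethoxy)-3-(2-methylbut-3-en-2-yl)benzaldehyde; 8 chloroacetone
Product: 10 1-Ar-ethanone (2-acetyl-4,6-bis(methoxymethoxy)-7-(2-methylbut-3-en-2-yl)benzofuran), via aryloxyacetone 9 (not isolated)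
Conditions: K2CO3, KI (cat.), DMF, 80 °C
Reagents that add atoms: none
Why: Rap–Stoermer condensation, in which the phenoxide is alkylated by the α-chloroketone to ether 9, whose activated methylene adds to the neighbouring aldehyde (5-exo-trig aldol) and dehydrates to the aromatic 2-acetylbenzofuran, closing ring B.

Step 6
Reactants: 10 1-Ar-ethanone
Product: 12 Ar-ethyne (2-ethynyl-4,6-bis(methoxymethoxy)-7-(2-methylbut-3-en-2-yl)benzofuran), via enol phosphate 11 (not isolated)
Conditions: LiN(i-Pr)2 (1.1 equiv), THF, −78 °C; ClP(O)(OEt)2; then LiN(i-Pr)2 (2.3 equiv), −78 to 25 °C; H2O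
Reagents that add atoms: none
Why: Conversion of a methyl ketone into a terminal alkyne by O-phosphorylation of the lithium enolate and base-induced 1,2-elimination of diethyl phosphate, a standard one-pot sequence for aryl methyl ketones to which the acetals and the quaternary allyl group are inert.

Step 7
Reactants: 12 Ar-ethyne; 13 3-methylbut-2-enal
Product: 14 1-Ar-5-methylhex-4-en-1-yn-3-ol (racemic)
Conditions: n-BuLi (1.0 equiv), THF, −78 °C; then 13, −78 to 0 °C; H2O
Reagents that add atoms: none
Why: 1,2-Addition of a lithium acetylide to an enal, in which the hard alkynyl nucleophile attacks the aldehyde carbon, and the carbinol centre, formed racemic, is removed in the next step.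

Step 8
Reactants: 14 1-Ar-5-methylhex-4-en-1-yn-3-ol
Product: 15 1-Ar-5-methylhex-4-en-1-yn-3-one
Conditions: MnO2 (activated, excess), CH2Cl2, 25 °C
Reagents that add atoms: none
Why: MnO2 oxidation of an alcohol that is both propargylic and allylic is fast and neutral, so the acetals, the terminal alkene and the electron-rich benzofuran should be untouched.

Step 9
Reactants: 16 methyl acetoacetate; 2 prenyl bromide
Product: 17 methyl 7-methyl-3-oxooct-6-enoate
Conditions: LiN(i-Pr)2 (2.1 equiv), THF, 0 °C; then 2, 0 to 25 °C; H2O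
Reagents that add atoms: none
Why: γ-Alkylation of the acetoacetate dianion, whose terminal carbanion is the more reactive site and should take the allylic bromide by SN2 at C4.

Step 10
Reactants: 17 methyl 7-methyl-3-oxooct-6-enoate
Product: 18 methyl 7-methyl-3-(trimethylsilyloxy)octa-2,6-dienoate (E/Z mixture)
Conditions: Me3SiCl, Et3N, toluene, 25 °C
Reagents that add atoms: chlorotrimethylsilane, C[Si](C)(C)Cl
Why: O-Silylation of the β-keto ester enol gives the silyl enol ether, the usual first stage of bis(silyl enol ether) preparation.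

Step 11
Reactants: 18 methyl 7-methyl-3-(trimethylsilyloxy)octa-2,6-dienoate
Product: 19 (3Z)-1-methoxy-7-methyl-1,3-bis(trimethylsilyloxy)octa-1,3,6-triene
Conditions: LiN(i-Pr)2, THF, −78 °C; Me3SiCl, −78 to 0 °C; used without chromatography
Reagents that add atoms: chlorotrimethylsilane, C[Si](C)(C)Cl
Why: Kinetic γ-deprotonation of the β-silyloxy enoate and O-silylation of the ester dienolate gives the 1,3-bis(silyl enol ether), and the side chain is expected to sit trans to C2 (3Z), the geometry that leaves the s-cis diene accessible.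

Step 12
Reactants: 15 1-Ar-5-methylhex-4-en-1-yn-3-one; 19 (3Z)-1-methoxy-7-methyl-1,3-bis(trimethylsilyloxy)octa-1,3,6-triene
Product: 22 1-[2-Ar-4,6-dihydroxy-3-(3-methylbut-2-enyl)phenyl]-3-methylbut-2-en-1-one, via cycloadduct 20 (not isolated), via bis(trimethylsilyl) ether 21 (not isolated)
Conditions: 19 (2.5 equiv), toluene, 25 to 90 °C, sealed tube; then 1 M aq. HCl, THF, 0 °C
Reagents that add atoms: none
Why: The electron-rich diene 19 and the electron-poor triple bond of 15 should combine in a polar, asynchronous Diels–Alder reaction in which the prenyl-bearing diene terminus C4, the most nucleophilic site, bonds to the ynone β carbon that carries the benzofuran (C1'–C2') and the ketene acetal carbon C1 bonds to the α carbon (C5'–C6'). The closest known reaction type is the cycloaddition of 1-alkoxy-1,3-bis(silyloxy)-1,3-dienes to acetylenic ketones and esters, which gives resorcinols after loss of the alcohol. Ring C is closed as a six-membered carbocycle by this intermolecular [4+2] cycloaddition, and the 1,4-cyclohexadiene 20 aromatises by 1,4-elimination of methanol to the bis(silyl) ether 21, which cold dilute acid desilylates without touching the acetals. The two sp3 centres of 20 are both erased on aromatisation, so no stereocentre has to be controlled. The step needs regioselectivity, which the matched polarisation of ketene acetal diene and acyl alkyne secures and which places the acyl group next to the C5' hydroxyl; it needs chemoselectivity for the triple bond, which the β,β-dimethyl substitution of the enone alkene secures; and it needs [4+2] over Michael–aldol closure, which the absence of a Lewis acid and the hindered cross-conjugated carbonyl favour.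

Step 13
Reactants: 22 1-[2-Ar-4,6-dihydroxy-3-(3-methylbut-2-enyl)phenyl]-3-methylbut-2-en-1-one
Product: 23 5-Ar-7-hydroxy-2,2-dimethyl-6-(3-methylbut-2-enyl)chroman-4-one
Conditions: K2CO3 (0.2 equiv), MeOH, 25 °C
Reagents that add atoms: none
Why: Intramolecular oxa-Michael addition (6-endo-trig), in which only the C5' hydroxyl lies ortho to the enone and its phenoxide adds to the dimethyl-substituted β carbon to close ring D as the 2,2-dimethylchroman-4-one; any chromanone already formed during the work-up of step 12 converges here.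

Step 14
Reactants: 23 5-Ar-7-hydroxy-2,2-dimethyl-6-(3-methylbut-2-enyl)chroman-4-one
Product: 26 5-Ar-2,2-dimethyl-6-(3-methylbut-2-enyl)chroman-7-ol, via chroman-4-ol 24 (not isolated), via quinone methide 25 (not isolated)
Conditions: NaBH4 (excess), EtOH, 25 °C; then 2 M aq. NaOH, 80 °C; neutralise to pH 6–7
Reagents that add atoms: none
Why: Borohydride reduction of the ketone followed by base-induced hydrogenolysis of the para-hydroxybenzylic alcohol, in which the C7 phenoxide expels hydroxide from C4 and the resulting para-quinone methide takes hydride by 1,6-addition, a known acid-free way from para-hydroxyaryl ketones to alkylphenols that should spare both alkenes, the acetals and the benzofuran.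

Step 15
Reactants: 26 5-Ar-2,2-dimethyl-6-(3-methylbut-2-enyl)chroman-7-ol
Product: 27 Artopetelin C
Conditions: 3 M aq. HCl, MeOH, 40 °C, stopped at full conversion
Reagents that add atoms: none
Why: Acid-catalysed acetal exchange (methanolysis of the two methoxymethyl ethers) frees the ring A phenols under conditions mild enough that the ortho-prenyl and ortho-(1,1-dimethylallyl) phenols should not yet cyclise onto their alkenes.

**Compound list**

1 | 2,4,6-trihydroxybenzaldehyde | O=Cc1c(O)cc(O)cc1O | starting material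
2 | prenyl bromide (1-bromo-3-methylbut-2-ene) | CC(C)=CCBr | starting material
3 | 2,6-dihydroxy-4-(3-methylbut-2-enyloxy)benzaldehyde | O=Cc1c(O)cc(OCC=C(C)C)cc1O | intermediate
4 | 2-hydroxy-6-(methoxymethoxy)-4-(3-methylbut-2-enyloxy)benzaldehyde | O=Cc1c(O)cc(OCC=C(C)C)cc1OCOC | intermediate
5 | 4-formyl-5-hydroxy-3-(methoxymethoxy)-6-(2-methylbut-3-en-2-yl)cyclohexa-2,4-dien-1-one (ortho-dienone, racemic, not isolated) | O=CC1=C(O)C(C(C)(C)C=C)C(=O)C=C1OCOC | intermediate
6 | 2,4-dihydroxy-6-(methoxymethoxy)-3-(2-methylbut-3-en-2-yl)benzaldehyde | O=Cc1c(O)c(C(C)(C)C=C)c(O)cc1OCOC | intermediate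
7 | 2-hydroxy-4,6-bis(methoxymethoxy)-3-(2-methylbut-3-en-2-yl)benzaldehyde | O=Cc1c(O)c(C(C)(C)C=C)c(OCOC)cc1OCOC | intermediate
8 | chloroacetone (1-chloropropan-2-one) | CC(=O)CCl | starting material
9 | 1-[2-formyl-3,5-bis(methoxymethoxy)-6-(2-methylbut-3-en-2-yl)phenoxy]propan-2-one (aryloxyacetone, not isolated) | CC(=O)COc1c(C=O)c(OCOC)cc(OCOC)c1C(C)(C)C=C | intermediate
10 | 1-[4,6-bis(methoxymethoxy)-7-(2-methylbut-3-en-2-yl)-1-benzofuran-2-yl]ethanone | CC(=O)c1cc2c(OCOC)cc(OCOC)c(C(C)(C)C=C)c2o1 | intermediate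
11 | diethyl 1-[4,6-bis(methoxymethoxy)-7-(2-methylbut-3-en-2-yl)-1-benzofuran-2-yl]ethenyl phosphate (enol phosphate, not isolated) | C=C(OP(=O)(OCC)OCC)c1cc2c(OCOC)cc(OCOC)c(C(C)(C)C=C)c2o1 | intermediate
12 | 2-ethynyl-4,6-bis(methoxymethoxy)-7-(2-methylbut-3-en-2-yl)-1-benzofuran | C#Cc1cc2c(OCOC)cc(OCOC)c(C(C)(C)C=C)c2o1 | intermediate
13 | 3-methylbut-2-enal | CC(C)=CC=O | starting material
14 | 1-[4,6-bis(methoxymethoxy)-7-(2-methylbut-3-en-2-yl)-1-benzofuran-2-yl]-5-methylhex-4-en-1-yn-3-ol (racemic) | CC(C)=CC(O)C#Cc1cc2c(OCOC)cc(OCOC)c(C(C)(C)C=C)c2o1 | intermediate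
15 | 1-[4,6-bis(methoxymethoxy)-7-(2-methylbut-3-en-2-yl)-1-benzofuran-2-yl]-5-methylhex-4-en-1-yn-3-one | CC(C)=CC(=O)C#Cc1cc2c(OCOC)cc(OCOC)c(C(C)(C)C=C)c2o1 | intermediate
16 | methyl acetoacetate (methyl 3-oxobutanoate) | COC(=O)CC(C)=O | starting material
17 | methyl 7-methyl-3-oxooct-6-enoate | COC(=O)CC(=O)CCC=C(C)C | intermediate
18 | methyl 7-methyl-3-(trimethylsilyloxy)octa-2,6-dienoate (C2=C3 E/Z mixture) | COC(=O)C=C(O[Si](C)(C)C)CCC=C(C)C | intermediate
19 | (3Z)-1-methoxy-7-methyl-1,3-bis(trimethylsilyloxy)octa-1,3,6-triene (C1=C2 geometry unassigned) | COC(O[Si](C)(C)C)=C/C(O[Si](C)(C)C)=C/CC=C(C)C | intermediate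
20 | 1-{2-Ar-6-methoxy-3-(3-methylbut-2-enyl)-4,6-bis(trimethylsilyloxy)cyclohexa-1,4-dien-1-yl}-3-methylbut-2-en-1-one (cycloadduct, diastereomer mixture, not isolated) | COC1(O[Si](C)(C)C)C=C(O[Si](C)(C)C)C(CC=C(C)C)C(c2cc3c(OCOC)cc(OCOC)c(C(C)(C)C=C)c3o2)=C1C(=O)C=C(C)C | intermediate
21 | 1-[2-Ar-3-(3-methylbut-2-enyl)-4,6-bis(trimethylsilyloxy)phenyl]-3-methylbut-2-en-1-one (not isolated) | C[Si](C)(C)Oc1cc(O[Si](C)(C)C)c(CC=C(C)C)c(-c2cc3c(OCOC)cc(OCOC)c(C(C)(C)C=C)c3o2)c1C(=O)C=C(C)C | intermediate
22 | 1-{2-[4,6-bis(methoxymethoxy)-7-(2-methylbut-3-en-2-yl)-1-benzofuran-2-yl]-4,6-dihydroxy-3-(3-methylbut-2-enyl)phenyl}-3-methylbut-2-en-1-one | Oc1cc(O)c(CC=C(C)C)c(-c2cc3c(OCOC)cc(OCOC)c(C(C)(C)C=C)c3o2)c1C(=O)C=C(C)C | intermediate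
23 | 5-[4,6-bis(methoxymethoxy)-7-(2-methylbut-3-en-2-yl)-1-benzofuran-2-yl]-7-hydroxy-2,2-dimethyl-6-(3-methylbut-2-enyl)chroman-4-one | CC1(C)CC(=O)c2c(O1)cc(O)c(CC=C(C)C)c2-c3cc4c(OCOC)cc(OCOC)c(C(C)(C)C=C)c4o3 | intermediate
24 | 5-[4,6-bis(methoxymethoxy)-7-(2-methylbut-3-en-2-yl)-1-benzofuran-2-yl]-2,2-dimethyl-6-(3-methylbut-2-enyl)chromane-4,7-diol (racemic, not isolated) | CC1(C)CC(O)c2c(O1)cc(O)c(CC=C(C)C)c2-c3cc4c(OCOC)cc(OCOC)c(C(C)(C)C=C)c4o3 | intermediate
25 | 5-[4,6-bis(methoxymethoxy)-7-(2-methylbut-3-en-2-yl)-1-benzofuran-2-yl]-2,2-dimethyl-6-(3-methylbut-2-enyl)-2,3-dihydro-7H-chromen-7-one (para-quinone methide, not isolated) | CC1(C)CC=C2C(-c3cc4c(OCOC)cc(OCOC)c(C(C)(C)C=C)c4o3)=C(CC=C(C)C)C(=O)C=C2O1 | intermediate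
26 | 5-[4,6-bis(methoxymethoxy)-7-(2-methylbut-3-en-2-yl)-1-benzofuran-2-yl]-2,2-dimethyl-6-(3-methylbut-2-enyl)chroman-7-ol | CC1(C)CCc2c(O1)cc(O)c(CC=C(C)C)c2-c3cc4c(OCOC)cc(OCOC)c(C(C)(C)C=C)c4o3 | intermediate
27 | Artopetelin C, 5-[4,6-dihydroxy-7-(2-methylbut-3-en-2-yl)-1-benzofuran-2-yl]-2,2-dimethyl-6-(3-methylbut-2-enyl)chroman-7-ol | C=CC(C)(C)c1c(O)cc(O)c2cc(-c3c(CC=C(C)C)c(O)cc4c3CCC(C)(C)O4)oc12 | target

**Step count and risks**

Total: 15 steps. Longest linear sequence: 12 steps (steps 1–8, then 12–15); the diene branch (steps 9–11) joins at step 12.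

Most likely to fail, in this order:

Step 12. The cycloaddition joins a substituted diene terminus to an aryl-substituted alkyne carbon and may be too slow at temperatures the bis(silyl enol ether) tolerates. Protodesilylation of the diene, or a stepwise Michael addition followed by aldol closure onto the ketone, could then take over. The fallback carries a smaller and more electrophilic acyl group through the cycloaddition and completes the enone afterwards. It sets out from alkyne 12 and uses diene 19 unchanged. Lithiation and formylation of 12 (n-BuLi, THF, −78 °C; DMF; aqueous KH2PO4) should give 3-Ar-prop-2-ynal F1. F1 and 19 in toluene at 25–60 °C should give the cycloadduct F2, which loses methanol to the bis(trimethylsilyl) ether F3. Cold dilute HCl should then release 2-Ar-4,6-dihydroxy-3-(3-methylbut-2-enyl)benzaldehyde F4. Addition of Me2C=CHMgBr (3.5 equiv, THF, 0 °C) should give the allylic carbinol 1-[2-Ar-4,6-dihydroxy-3-(3-methylbut-2-enyl)phenyl]-3-methylbut-2-en-1-ol F5, which is oxidised at once with MnO2 in CH2Cl2. The route is rejoined at enone 22.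

Step 14. Reduction of the ketone may stall once the para phenoxide has formed. The chromanone may also reopen by retro-oxa-Michael reaction in hot alkali, or the quinone methide may tautomerise to the 2H-chromene faster than it captures hydride. The fallback separates reduction from hydrogenolysis and changes the leaving group from hydroxide to acetate. It sets out from chromanone 23: LiAlH4 (THF, 0 °C) should give the diol 24, now isolated. Ac2O, pyridine and DMAP (cat.) should convert it into 5-Ar-2,2-dimethyl-6-(3-methylbut-2-enyl)chromane-4,7-diyl diacetate F6. NaBH4 with one equivalent of aqueous NaOH in THF/EtOH at 0 to 25 °C then cleaves the aryl acetate. The phenoxide expels the benzylic acetate at room temperature, and the quinone methide 25 is reduced in the presence of excess hydride. The route is rejoined at chroman 26.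

Step 3. The [3,3] shift may go partly to C5. At 190 °C the product, with two free hydroxyls flanking the 1,1-dimethylallyl group, may also cyclise onto the alkene or isomerise by the abnormal Claisen pathway. The fallback moves the rearrangement to the benzofuran stage, where the ring fusion replaces chelation as the directing element and only one free hydroxyl ends up next to the allyl unit. It sets out from aldehyde 4. Condensation with chloroacetone 8 (K2CO3, KI, DMF, 80 °C) should pass through 1-[2-formyl-3-(methoxymethoxy)-5-(3-methylbut-2-enyloxy)phenoxy]propan-2-one F7 to 1-[4-(methoxymethoxy)-6-(3-methylbut-2-enyloxy)-1-benzofuran-2-yl]ethanone F8. Heating F8 (PhNEt2, 190 °C) should shift the allyl unit across the C6–C7 bond, which has the higher double-bond character in a benzofuran, while the para position C3a is blocked. This passes through the 7H-dienone F9 to 1-[6-hydroxy-4-(methoxymethoxy)-7-(2-methylbut-3-en-2-yl)-1-benzofuran-2-yl]ethanone F10. Methoxymethylation (MOMCl, i-Pr2NEt, CH2Cl2) then gives ketone 10, where the route is rejoined.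

**Further compounds**

F1 | step 12 | 3-[4,6-bis(methoxymethoxy)-7-(2-methylbut-3-en-2-yl)-1-benzofuran-2-yl]prop-2-ynal | O=CC#Cc1cc2c(OCOC)cc(OCOC)c(C(C)(C)C=C)c2o1
F2 | step 12 | 2-Ar-6-methoxy-3-(3-methylbut-2-enyl)-4,6-bis(trimethylsilyloxy)cyclohexa-1,4-diene-1-carbaldehyde (cycloadduct, not isolated) | COC1(O[Si](C)(C)C)C=C(O[Si](C)(C)C)C(CC=C(C)C)C(c2cc3c(OCOC)cc(OCOC)c(C(C)(C)C=C)c3o2)=C1C=O
F3 | step 12 | 2-Ar-3-(3-methylbut-2-enyl)-4,6-bis(trimethylsilyloxy)benzaldehyde (not isolated) | C[Si](C)(C)Oc1cc(O[Si](C)(C)C)c(CC=C(C)C)c(-c2cc3c(OCOC)cc(OCOC)c(C(C)(C)C=C)c3o2)c1C=O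
F4 | step 12 | 2-[4,6-bis(methoxymethoxy)-7-(2-methylbut-3-en-2-yl)-1-benzofuran-2-yl]-4,6-dihydroxy-3-(3-methylbut-2-enyl)benzaldehyde | Oc1cc(O)c(CC=C(C)C)c(-c2cc3c(OCOC)cc(OCOC)c(C(C)(C)C=C)c3o2)c1C=O
F5 | step 12 | 1-{2-[4,6-bis(methoxymethoxy)-7-(2-methylbut-3-en-2-yl)-1-benzofuran-2-yl]-4,6-dihydroxy-3-(3-methylbut-2-enyl)phenyl}-3-methylbut-2-en-1-ol (racemic) | Oc1cc(O)c(CC=C(C)C)c(-c2cc3c(OCOC)cc(OCOC)c(C(C)(C)C=C)c3o2)c1C(O)C=C(C)C
F6 | step 14 | 5-[4,6-bis(methoxymethoxy)-7-(2-methylbut-3-en-2-yl)-1-benzofuran-2-yl]-2,2-dimethyl-6-(3-methylbut-2-enyl)chromane-4,7-diyl diacetate (racemic) | CC1(C)CC(OC(C)=O)c2c(O1)cc(OC(C)=O)c(CC=C(C)C)c2-c3cc4c(OCOC)cc(OCOC)c(C(C)(C)C=C)c4o3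
F7 | step 3 | 1-[2-formyl-3-(methoxymethoxy)-5-(3-methylbut-2-enyloxy)phenoxy]propan-2-one (not isolated) | CC(=O)COc1cc(OCC=C(C)C)cc(OCOC)c1C=O
F8 | step 3 | 1-[4-(methoxymethoxy)-6-(3-methylbut-2-enyloxy)-1-benzofuran-2-yl]ethanone | CC(=O)c1cc2c(OCOC)cc(OCC=C(C)C)cc2o1
F9 | step 3 | 2-acetyl-4-(methoxymethoxy)-7-(2-methylbut-3-en-2-yl)-1-benzofuran-6(7H)-one (dienone, racemic, not isolated) | CC(=O)C1=CC2=C(O1)C(C(C)(C)C=C)C(=O)C=C2OCOC
F10 | step 3 | 1-[6-hydroxy-4-(methoxymethoxy)-7-(2-methylbut-3-en-2-yl)-1-benzofuran-2-yl]ethanone | CC(=O)c1cc2c(OCOC)cc(O)c(C(C)(C)C=C)c2o1
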